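**Strategy**

Ring C of the flavanone is cut at C3–C4 and at O1–C8a, which leaves a ring A methyl 2-fluorobenzoate and the methyl ketone of ring B. The plan exploits the ortho relationship between the C4 carbonyl and the oxygen-bearing carbon C8a on ring A: Claisen acylation of the ketone enolate makes C3–C4, and the new C4 ketone then activates the neighbouring C8a–F bond for displacement by the diketone enolate oxygen, the future O1. One operation thus joins the two halves and closes ring C as a flavone. Asymmetric copper hydride conjugate reduction then sets C2 as S, and acid removes the MOM group.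

Key step: step 5

Remark on the chemistry: 4-bromo-3-fluorophenol and 2,2-dimethyl-2H-chromene-6-carbonitrile are taken as purchasable. The (S) antipode of DTBM-SEGPHOS is assumed to deliver hydride to the face of C2 that leads to the 2S product; if a trial on the substrate shows the opposite sense, the (R) ligand is used instead.

**Route**

Step 1
Reactants: 1 4-bromo-3-fluorophenol
Product: 2 1-bromo-2-fluoro-4-(methoxymethoxy)benzene
Conditions: MOMCl, iPr2NEt, CH2Cl2, 0 → 23 °C
Reagents that add atoms: chloromethyl methyl ether (MOMCl), COCCl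
Why: O-alkylation of the phenol by the reactive α-chloro ether under amine base (Williamson-type etherification) should give the MOM acetal, which later helps to direct the lithiation and is stable to every basic step that follows.

Step 2
Reactants: 2 1-bromo-2-fluoro-4-(methoxymethoxy)benzene
Product: 5 1-bromo-2-fluoro-4-(methoxymethoxy)-3-(3-methylbut-2-en-1-yl)benzene, via aryllithium 3 (not isolated), via arylcopper 4 (not isolated)
Conditions: LiN(iPr)2 (1.1 equiv), THF, −78 °C; CuBr·SMe2 (1.1 equiv), −78 °C; prenyl bromide (1.5 equiv), −78 → 0 °C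
Reagents that add atoms: prenyl bromide (1-bromo-3-methylbut-2-ene), CC(C)=CCBr
Why: Directed ortho-metalation, in which the only C–H flanked by fluorine and the MOM ether is by far the most acidic and the amide base does not touch the C–Br bond at −78 °C, followed by transmetalation to copper and allylic substitution of prenyl bromide at its primary carbon, should place the prenyl group between F and OMOM.

Step 3
Reactants: 5 1-bromo-2-fluoro-4-(methoxymethoxy)-3-(3-methylbut-2-en-1-yl)benzene
Product: 7 methyl 2-fluoro-4-(methoxymethoxy)-3-(3-methylbut-2-en-1-yl)benzoate, via aryllithium 6 (not isolated)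
Conditions: n-BuLi (1.05 equiv), THF, −78 °C; then transfer into ClCO2Me (3 equiv), THF, −78 °C
Reagents that add atoms: methyl chloroformate, COC(=O)Cl
Why: Bromine–lithium exchange is faster than any deprotonation at −78 °C, the ortho-fluoro aryllithium does not lose LiF at this temperature, and inverse addition into excess chloroformate (acyl substitution) should give the ester without double addition.

Step 4
Reactants: 8 2,2-dimethyl-2H-chromene-6-carbonitrile
Product: 10 1-(2,2-dimethyl-2H-chromen-6-yl)ethan-1-one, via N-magnesio ketimine 9 (not isolated)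
Conditions: MeMgBr (1.5 equiv), THF, 0 → 50 °C; then 1 M aq. HCl, 0 → 23 °C
Reagents that add atoms: methylmagnesium bromide, C[Mg]Br; water, O
Why: Grignard addition to an aryl nitrile stops at the metalated ketimine, which cold dilute acid hydrolyses to the methyl ketone, and the chromene ether and alkene are inert to both stages.

Step 5
Reactants: 10 1-(2,2-dimethyl-2H-chromen-6-yl)ethan-1-one; 7 methyl 2-fluoro-4-(methoxymethoxy)-3-(3-methylbut-2-en-1-yl)benzoate
Product: 12 2-(2,2-dimethyl-2H-chromen-6-yl)-7-(methoxymethoxy)-8-(3-methylbut-2-en-1-yl)-4H-chromen-4-one, via 1,3-diketone 11 (not isolated)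
Conditions: NaH (2.5 equiv), THF, 0 → 65 °C; then DMF added after gas evolution has ceased, 90 °C
Reagents that add atoms: none
Why: NaH converts 10 into its sodium enolate, which adds to the ester carbonyl of 7 and expels methoxide (crossed Claisen condensation, 7 has no α-hydrogen), so the C3–C4 bond forms and the product rests as the sodium enolate of 1,3-diketone 11; on heating in DMF the enolate oxygen that stems from the ketone of 10 adds to C8a and fluoride leaves through a Meisenheimer-type anion delocalised into the new C4 carbonyl, which forms O1–C8a. The closest known reaction type is the one-pot Claisen condensation and intramolecular SNAr that turns 2-fluorobenzoyl donors and methyl ketones into chromones and flavones. Ring C closes by a 6-endo-trig addition–elimination, since the attacked C4a=C8a bond lies inside the new ring. No stereocentre is formed because C2 emerges trigonal; it is set in step 6. The step needs C- over O-acylation, which the irreversible deprotonation of 11 should secure, and ring closure over intermolecular fluoride displacement by methoxide or a second enolate, which should be secured because the fluoride of 7 is only weakly activated by an ester para to the MOM ether, whereas the ketone of 11 activates it strongly and holds the oxygen nucleophile in reach for a six-membered closure.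

Step 6
Reactants: 12 2-(2,2-dimethyl-2H-chromen-6-yl)-7-(methoxymethoxy)-8-(3-methylbut-2-en-1-yl)-4H-chromen-4-one
Product: 14 (2S)-2-(2,2-dimethyl-2H-chromen-6-yl)-7-(methoxymethoxy)-8-(3-methylbut-2-en-1-yl)-2,3-dihydro-4H-chromen-4-one, via enol silane 13 (not isolated)
Conditions: Cu(OAc)2 (5 mol %), (S)-DTBM-SEGPHOS (5.5 mol %), (EtO)2MeSiH (3 equiv), toluene, −20 → 0 °C; then 1 M aq. HCl, THF, 0 °C
Reagents that add atoms: none
Why: Asymmetric copper hydride conjugate reduction of a chromone (the divalent copper acetate is reduced by the silane to a ligand-bound monovalent copper hydride) should deliver hydride to one face of C2 so that the C2 stereocentre is set under catalyst control, the copper enolate is silylated to enol silane 13, which shields C4 from 1,2-reduction, cold dilute acid then frees the ketone without base so that the retro-oxa-Michael path to racemisation stays closed, and the hindered chromene alkene and the trisubstituted prenyl alkene should not be hydrocuprated at this temperature.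

Step 7
Reactants: 14 (2S)-2-(2,2-dimethyl-2H-chromen-6-yl)-7-(methoxymethoxy)-8-(3-methylbut-2-en-1-yl)-2,3-dihydro-4H-chromen-4-one
Product: 15 (2S)-2-(2,2-dimethyl-2H-chromen-6-yl)-7-hydroxy-8-(3-methylbut-2-en-1-yl)-2,3-dihydro-4H-chromen-4-one
Conditions: 2 M aq. HCl, MeOH, 40 °C
Reagents that add atoms: none
Why: Acid-catalysed acetal exchange with methanol should remove the MOM group, the C2 stereocentre is not at risk because flavanones racemise through base-mediated ring opening and not in dilute acid, and the mild temperature should keep the prenyl group from cyclising onto the new phenol.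

**Compound list**

1 | 4-bromo-3-fluorophenol | Oc1ccc(Br)c(F)c1 | starting material
2 | 1-bromo-2-fluoro-4-(methoxymethoxy)benzene | COCOc1ccc(Br)c(F)c1 | intermediate
3 | [3-bromo-2-fluoro-6-(methoxymethoxy)phenyl]lithium | COCOc1ccc(Br)c(F)c1[Li] | intermediate
4 | [3-bromo-2-fluoro-6-(methoxymethoxy)phenyl]copper | COCOc1ccc(Br)c(F)c1[Cu] | intermediate
5 | 1-bromo-2-fluoro-4-(methoxymethoxy)-3-(3-methylbut-2-en-1-yl)benzene | COCOc1ccc(Br)c(F)c1CC=C(C)C | intermediate
6 | [2-fluoro-4-(methoxymethoxy)-3-(3-methylbut-2-en-1-yl)phenyl]lithium | COCOc1ccc([Li])c(F)c1CC=C(C)C | intermediate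
7 | methyl 2-fluoro-4-(methoxymethoxy)-3-(3-methylbut-2-en-1-yl)benzoate | COC(=O)c1ccc(OCOC)c(CC=C(C)C)c1F | intermediate
8 | 2,2-dimethyl-2H-chromene-6-carbonitrile | N#Cc1ccc2c(c1)C=CC(C)(C)O2 | starting material
9 | N-(bromomagnesio) ketimine of 1-(2,2-dimethyl-2H-chromen-6-yl)ethan-1-one | CC(=N[Mg]Br)c1ccc2c(c1)C=CC(C)(C)O2 | intermediate
10 | 1-(2,2-dimethyl-2H-chromen-6-yl)ethan-1-one | CC(=O)c1ccc2c(c1)C=CC(C)(C)O2 | intermediate
11 | 1-(2,2-dimethyl-2H-chromen-6-yl)-3-[2-fluoro-4-(methoxymethoxy)-3-(3-methylbut-2-en-1-yl)phenyl]propane-1,3-dione | CC(C)=CCc1c(OCOC)ccc(C(=O)CC(=O)c2ccc3c(c2)C=CC(C)(C)O3)c1F | intermediate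
12 | 2-(2,2-dimethyl-2H-chromen-6-yl)-7-(methoxymethoxy)-8-(3-methylbut-2-en-1-yl)-4H-chromen-4-one | CC(C)=CCc1c(OCOC)ccc2c1OC(c1ccc3c(c1)C=CC(C)(C)O3)=CC2=O | intermediate
13 | (2S)-4-{[diethoxy(methyl)silyl]oxy}-2-(2,2-dimethyl-2H-chromen-6-yl)-7-(methoxymethoxy)-8-(3-methylbut-2-en-1-yl)-2H-chromene | CC(C)=CCc1c(OCOC)ccc2c1O[C@H](c1ccc3c(c1)C=CC(C)(C)O3)C=C2O[Si](C)(OCC)OCC | intermediate
14 | (2S)-2-(2,2-dimethyl-2H-chromen-6-yl)-7-(methoxymethoxy)-8-(3-methylbut-2-en-1-yl)-2,3-dihydro-4H-chromen-4-one | CC(C)=CCc1c(OCOC)ccc2c1O[C@H](c1ccc3c(c1)C=CC(C)(C)O3)CC2=O | intermediate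
15 | (2S)-2-(2,2-dimethyl-2H-chromen-6-yl)-7-hydroxy-8-(3-methylbut-2-en-1-yl)-2,3-dihydro-4H-chromen-4-one | CC(C)=CCc1c(O)ccc2c1O[C@H](c1ccc3c(c1)C=CC(C)(C)O3)CC2=O | target

**Totals**

Total step count: 7
Longest linear sequence: 6 steps (steps 1, 2, 3, 5, 6, 7)

**Steps most likely to fail**

1. Step 6. Hydride transfer may be slow because the enone is doubly deactivated (C2 carries the ring oxygen and an electron-rich aryl group, C4 is para to the MOM ether). Facial selectivity may be poor for a 2-aryl chromone, the carbonyl may be over-reduced, or the chromene alkene may be hydrocuprated. The fallback sets out from flavone 12. Conjugate reduction with LiBH(s-Bu)3 in THF at −78 °C, with a cold acidic quench, should give racemic 2-(2,2-dimethyl-2H-chromen-6-yl)-7-(methoxymethoxy)-8-(3-methylbut-2-en-1-yl)-2,3-dihydro-4H-chromen-4-one F1. Kinetic resolution by asymmetric transfer hydrogenation (RuCl[(R,R)-TsDPEN](p-cymene) or its antipode, whichever reduces the 2R ketone faster in a trial; HCO2H/Et3N, EtOAc, 23 °C; stopped near half conversion) should reduce the 2R ketone to (2R,4R)-2-(2,2-dimethyl-2H-chromen-6-yl)-7-(methoxymethoxy)-8-(3-methylbut-2-en-1-yl)-3,4-dihydro-2H-chromen-4-ol F2, which is separated by chromatography. The 2S ketone is recovered, and the fallback comes back to the route at 14.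

2. Step 5. Methoxide or a second enolate may displace the fluoride intermolecularly before ring closure. The chelated sodium diketonate may close slowly next to the C8 prenyl group, and hot base may move the prenyl double bond into conjugation. The fallback sets out from aryl bromide 5 and ketone 10 and forms the two bonds in separate operations without any alkoxide. Bromine–lithium exchange of 5 (n-BuLi, THF, −78 °C) and a DMF quench should give 2-fluoro-4-(methoxymethoxy)-3-(3-methylbut-2-en-1-yl)benzaldehyde F3. Aldol addition of the lithium enolate of 10 (LiN(iPr)2, THF, −78 °C) should give racemic 3-[2-fluoro-4-(methoxymethoxy)-3-(3-methylbut-2-en-1-yl)phenyl]-3-hydroxy-1-(2,2-dimethyl-2H-chromen-6-yl)propan-1-one F4. Oxidation with Dess–Martin periodinane (CH2Cl2, 23 °C) should give diketone 11, now isolated, and K2CO3 in DMF at 60–80 °C should close it to flavone 12, where the fallback comes back to the route.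

3. Step 2. The arylcopper may attack the tertiary end of prenyl bromide (SN2′ pathway), which would give the reverse-prenyl isomer, or homocoupling of the allylic bromide may consume the reagent. The fallback sets out from 2. The same lithiation and transmetalation, followed by allyl bromide, which has no regiochemical ambiguity, should give 1-bromo-2-fluoro-4-(methoxymethoxy)-3-(prop-2-en-1-yl)benzene F5. Olefin cross-metathesis with excess 2-methyl-2-butene (second-generation Grubbs catalyst, CH2Cl2, 40 °C) should then convert the allyl into the prenyl group and come back to the route at 5.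

**Further compounds**

F1 | step 6 | racemic 2-(2,2-dimethyl-2H-chromen-6-yl)-7-(methoxymethoxy)-8-(3-methylbut-2-en-1-yl)-2,3-dihydro-4H-chromen-4-one | CC(C)=CCc1c(OCOC)ccc2c1OC(c1ccc3c(c1)C=CC(C)(C)O3)CC2=O
F2 | step 6 | (2R,4R)-2-(2,2-dimethyl-2H-chromen-6-yl)-7-(methoxymethoxy)-8-(3-methylbut-2-en-1-yl)-3,4-dihydro-2H-chromen-4-ol | CC(C)=CCc1c(OCOC)ccc2c1O[C@@H](c1ccc3c(c1)C=CC(C)(C)O3)C[C@H]2O
F3 | step 5 | 2-fluoro-4-(methoxymethoxy)-3-(3-methylbut-2-en-1-yl)benzaldehyde | COCOc1ccc(C=O)c(F)c1CC=C(C)C
F4 | step 5 | racemic 3-[2-fluoro-4-(methoxymethoxy)-3-(3-methylbut-2-en-1-yl)phenyl]-3-hydroxy-1-(2,2-dimethyl-2H-chromen-6-yl)propan-1-one | COCOc1ccc(C(O)CC(=O)c2ccc3c(c2)C=CC(C)(C)O3)c(F)c1CC=C(C)C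
F5 | step 2 | 1-bromo-2-fluoro-4-(methoxymethoxy)-3-(prop-2-en-1-yl)benzene | COCOc1ccc(Br)c(F)c1CC=C
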